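**Plan**

1. Numbering: C1 is the ring CH–CH3, C2/C3 the ring CH2 groups, C4 the ring CH carrying the side chain; C5–C10 are the arene (C5 H, C6 bearing carboxyl C19, C7 OH, C8 OH, C9 bonded to C1, C10 bonded to C4); C11–C16 are the side chain (C11 with methyl C18, C15 with a methyl, C16 the OCH2).
2. Enabling feature: the C8 hydroxyl lies ortho to fusion carbon C9, so C9–C8 can be read as a former ethynyl group on C1 and C10/C5/C6/C7 as a former 4-substituted furan-2-yl on C4; ring B (C1–C4, C9, C10) and the arene can then be closed together from an acyclic furyl alkyne.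
3. Retrosynthetic cuts: ferulate C16–O; C7–O; C19 oxidation level; C9–C10 and C7–C8 (gold furan–yne phenol synthesis); C8–C9 (alkyne homologation); C4–C11 (Ireland–Claisen [3,3] shift); C1–C2 (syn-aldol); C13–C14 (copper-catalysed alkyl coupling).
4. Forward order: furyl enal plus propionyl oxazolidinone gives the allylic alcohol; esterification with the C11–C16 acid and Claisen rearrangement join the chain; CO2H becomes the C18 methyl, the alkene is saturated, C9 becomes ethynyl; gold closes ring B and the arene in one step; then C7–OH, C19 acid, ferulate, deprotection.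
5. Stereochemistry: C15 comes from (S)-3-bromo-2-methylpropan-1-ol; C1 from the Evans syn-aldol, whose C2 carbinol is relayed through a chair Claisen transition state to C4 and, through the E(O)-enolate, to C11; the key step creates no stereocentre.

Key step: step 20

Remark on the chemistry: TBDPS, TBS, TMS and MOM stand for tert-butyldiphenylsilyl, tert-butyldimethylsilyl, trimethylsilyl and methoxymethyl; (tributylstannyl)methanol, oxazolidinone 5, bromo alcohol 11, 5-bromopent-1-ene and the Ohira–Bestmann reagent are assumed to be purchasable.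

**Route**

Step 1
Reactants: 1 4-bromofuran-2-carbaldehyde
Product: 2 4-(hydroxymethyl)furan-2-carbaldehyde
Conditions: Bu3SnCH2OH, Pd(PPh3)4 (5 mol %), 1,4-dioxane, 100 °C
Reagents that add atoms: (tributylstannyl)methanol, OC[Sn](CCCC)(CCCC)CCCC
Why: Migita–Kosugi–Stille coupling, in which zerovalent palladium inserts into the C–Br bond activated by the formyl group, the hydroxymethyl group is transferred from tin and reductive elimination gives the alcohol without touching the aldehyde.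

Step 2
Reactants: 2 4-(hydroxymethyl)furan-2-carbaldehyde
Product: 3 4-[(TBDPS-oxy)methyl]furan-2-carbaldehyde
Conditions: TBDPSCl, imidazole, CH2Cl2, 0 °C → rt
Reagents that add atoms: tert-butyl(chloro)diphenylsilane, CC(C)(C)[Si](Cl)(c1ccccc1)c1ccccc1
Why: Imidazole-promoted silylation of a primary alcohol gives a robust silyl ether that keeps the furan electron-rich and outlasts the later acid-labile TBS ether.

Step 3
Reactants: 3 4-[(TBDPS-oxy)methyl]furan-2-carbaldehyde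
Product: 4 (E)-3-{4-[(TBDPS-oxy)methyl]furan-2-yl}prop-2-enal
Conditions: Ph3P=CHCHO (1.05 equiv), toluene, 80 °C
Reagents that add atoms: (triphenylphosphoranylidene)acetaldehyde, O=CC=P(c1ccccc1)(c1ccccc1)c1ccccc1
Why: Wittig olefination with a stabilised formylmethylene ylide should give the (E)-enal, and using about one equivalent of ylide limits the chain extension to a single vinylogation.

Step 4
Reactants: 4 (E)-3-{4-[(TBDPS-oxy)methyl]furan-2-yl}prop-2-enal; 5 (R)-4-benzyl-3-propionyloxazolidin-2-one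
Product: 8 (R)-4-benzyl-3-[(2R,3S,4E)-3-hydroxy-2-methyl-5-{4-[(TBDPS-oxy)methyl]furan-2-yl}pent-4-enoyl]oxazolidin-2-one, via boron enolate 6 (not isolated), via boron aldolate 7 (not isolated)
Conditions: 5, Bu2BOTf, i-Pr2NEt, CH2Cl2, 0 °C; then 4, −78 → 0 °C; pH 7 buffer, MeOH, H2O2, 0 °C
Reagents that add atoms: none
Why: Evans syn-aldol reaction, in which the Z-boron enolate 6 adds to the enal through a chair Zimmerman–Traxler transition state on the face away from the benzyl group of the (R)-auxiliary, setting C1 (R) and the C2 carbinol (S) as the syn pair.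

Step 5
Reactants: 8 (R)-4-benzyl-3-[(2R,3S,4E)-3-hydroxy-2-methyl-5-{4-[(TBDPS-oxy)methyl]furan-2-yl}pent-4-enoyl]oxazolidin-2-one
Product: 9 (2S,3S,4E)-2-methyl-5-{4-[(TBDPS-oxy)methyl]furan-2-yl}pent-4-ene-1,3-diol
Conditions: LiBH4, THF, 0 °C
Reagents that add atoms: none
Why: Reductive cleavage of the imide with LiBH4 gives the primary C9 alcohol without epimerising C1 and releases the auxiliary for reuse.

Step 6
Reactants: 9 (2S,3S,4E)-2-methyl-5-{4-[(TBDPS-oxy)methyl]furan-2-yl}pent-4-ene-1,3-diol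
Product: 10 (1E,3S,4S)-4-methyl-5-(TBS-oxy)-1-{4-[(TBDPS-oxy)methyl]furan-2-yl}pent-1-en-3-ol
Conditions: TBSCl (1.05 equiv), imidazole, CH2Cl2, −20 °C
Reagents that add atoms: tert-butyl(chloro)dimethylsilane, CC(C)(C)[Si](C)(C)Cl
Why: Sterically controlled monosilylation, since the primary C9 hydroxyl reacts far faster with TBSCl than the secondary allylic C2 hydroxyl, which stays free for esterification.

Step 7
Reactants: 11 (S)-3-bromo-2-methylpropan-1-ol
Product: 12 (S)-(3-bromo-2-methylpropoxy)(tert-butyl)diphenylsilane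
Conditions: TBDPSCl, imidazole, CH2Cl2, rt
Reagents that add atoms: tert-butyl(chloro)diphenylsilane, CC(C)(C)[Si](Cl)(c1ccccc1)c1ccccc1
Why: Standard silylation of the primary alcohol, carrying the future C15 stereocentre unchanged from the commercial bromo alcohol.

Step 8
Reactants: 12 (S)-(3-bromo-2-methylpropoxy)(tert-butyl)diphenylsilane
Product: 13 (R)-tert-butyl[(2-methyloct-7-en-1-yl)oxy]diphenylsilane
Conditions: pent-4-enylmagnesium bromide (from 5-bromopent-1-ene, Mg, THF), Li2CuCl4 (3 mol %), THF/NMP, 0 °C → rt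
Reagents that add atoms: pent-4-enylmagnesium bromide, C=CCCC[Mg]Br
Why: Copper-catalysed sp3–sp3 cross-coupling of a primary alkyl bromide with a primary Grignard reagent (Kochi-type coupling) forms C13–C14 and does not touch the stereocentre next to the reacting carbon.

Step 9
Reactants: 13 (R)-tert-butyl[(2-methyloct-7-en-1-yl)oxy]diphenylsilane
Product: 15 (R)-6-methyl-7-(TBDPS-oxy)heptanal, via ozonide 14 (not isolated)
Conditions: O3, CH2Cl2, −78 °C; then PPh3, −78 °C → rt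
Reagents that add atoms: ozone, [O-][O+]=O
Why: Ozonolysis with reductive work-up cleaves the terminal alkene to the aldehyde, and the silyl ether and saturated chain are inert to ozone at low temperature.

Step 10
Reactants: 15 (R)-6-methyl-7-(TBDPS-oxy)heptanal
Product: 16 (R)-6-methyl-7-(TBDPS-oxy)heptanoic acid
Conditions: NaClO2, NaH2PO4, 2-methylbut-2-ene, t-BuOH/H2O, rt
Reagents that add atoms: sodium chlorite, [Na+].[O-]Cl=O
Why: Pinnick oxidation converts the aldehyde into the acid under buffered conditions with the alkene additive scavenging hypochlorite.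

Step 11
Reactants: 10 (1E,3S,4S)-4-methyl-5-(TBS-oxy)-1-{4-[(TBDPS-oxy)methyl]furan-2-yl}pent-1-en-3-ol; 16 (R)-6-methyl-7-(TBDPS-oxy)heptanoic acid
Product: 17 (1E,3S,4S)-4-methyl-5-(TBS-oxy)-1-{4-[(TBDPS-oxy)methyl]furan-2-yl}pent-1-en-3-yl (R)-6-methyl-7-(TBDPS-oxy)heptanoate
Conditions: EDC·HCl, DMAP, CH2Cl2, 0 °C → rt
Reagents that add atoms: none
Why: Steglich esterification acylates the secondary allylic alcohol under neutral conditions that should not ionise the furyl-conjugated allylic system.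

Step 12
Reactants: 17 (1E,3S,4S)-4-methyl-5-(TBS-oxy)-1-{4-[(TBDPS-oxy)methyl]furan-2-yl}pent-1-en-3-yl (R)-6-methyl-7-(TBDPS-oxy)heptanoate
Product: 20 (2S,3S,4E,6R)-6-methyl-2-[(4R)-4-methyl-5-(TBDPS-oxy)pentyl]-7-(TBS-oxy)-3-{4-[(TBDPS-oxy)methyl]furan-2-yl}hept-4-enoic acid, via silyl ketene acetal 18 (not isolated), via trimethylsilyl ester 19 (not isolated)
Conditions: LiN(i-Pr)2 (commercial solution), THF, −78 °C; TMSCl/Et3N, −78 °C → rt, then 40 °C; aq. citric acid, MeOH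
Reagents that add atoms: none
Why: Ireland–Claisen rearrangement, in which kinetic deprotonation in THF gives the E(O)-enolate (C12 trans to OLi), trapping gives the (E)-silyl ketene acetal 18, and its [3,3] shift through a chair transition state with the C1-bearing substituent of the (S)-carbinol equatorial relays the C2 configuration to C4 (S) and C11 (S) while forming the (E)-C2=C3 alkene.

Step 13
Reactants: 20 (2S,3S,4E,6R)-6-methyl-2-[(4R)-4-methyl-5-(TBDPS-oxy)pentyl]-7-(TBS-oxy)-3-{4-[(TBDPS-oxy)methyl]furan-2-yl}hept-4-enoic acid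
Product: 21 (2S,3S,4E,6R)-6-methyl-2-[(4R)-4-methyl-5-(TBDPS-oxy)pentyl]-7-(TBS-oxy)-3-{4-[(TBDPS-oxy)methyl]furan-2-yl}hept-4-en-1-ol
Conditions: LiAlH4, THF, 0 °C → rt
Reagents that add atoms: none
Why: LiAlH4 reduces the carboxylic acid to the primary C18 alcohol without affecting silyl ethers, furan or the isolated alkene.

Step 14
Reactants: 21 (2S,3S,4E,6R)-6-methyl-2-[(4R)-4-methyl-5-(TBDPS-oxy)pentyl]-7-(TBS-oxy)-3-{4-[(TBDPS-oxy)methyl]furan-2-yl}hept-4-en-1-ol
Product: 22 (2S,3S,4E,6R)-6-methyl-2-[(4R)-4-methyl-5-(TBDPS-oxy)pentyl]-7-(TBS-oxy)-3-{4-[(TBDPS-oxy)methyl]furan-2-yl}hept-4-en-1-yl 4-methylbenzenesulfonate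
Conditions: TsCl, Et3N, DMAP (cat.), CH2Cl2, 0 °C → rt
Reagents that add atoms: 4-methylbenzenesulfonyl chloride, Cc1ccc(S(=O)(=O)Cl)cc1
Why: Sulfonylation of the primary alcohol turns C18–O into a leaving group for hydride displacement.

Step 15
Reactants: 22 (2S,3S,4E,6R)-6-methyl-2-[(4R)-4-methyl-5-(TBDPS-oxy)pentyl]-7-(TBS-oxy)-3-{4-[(TBDPS-oxy)methyl]furan-2-yl}hept-4-en-1-yl 4-methylbenzenesulfonate
Product: 23 2-[(2R,3E,5R,6S,10R)-2,6,10-trimethyl-1-(TBS-oxy)-11-(TBDPS-oxy)undec-3-en-5-yl]-4-[(TBDPS-oxy)methyl]furan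
Conditions: LiEt3BH, THF, 0 °C → rt
Reagents that add atoms: none
Why: SN2 hydride displacement of the primary tosylate by LiEt3BH delivers the C18 methyl group, the reagent being nucleophilic enough for a beta-branched tosylate and inert toward silyl ethers.

Step 16
Reactants: 23 2-[(2R,3E,5R,6S,10R)-2,6,10-trimethyl-1-(TBS-oxy)-11-(TBDPS-oxy)undec-3-en-5-yl]-4-[(TBDPS-oxy)methyl]furan
Product: 24 2-[(2R,5S,6S,10R)-2,6,10-trimethyl-1-(TBS-oxy)-11-(TBDPS-oxy)undecan-5-yl]-4-[(TBDPS-oxy)methyl]furan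
Conditions: TsNHNH2 (excess, in portions), NaOAc, DME/H2O, 85 °C
Reagents that add atoms: none
Why: Diimide generated in situ transfers two hydrogens to the isolated disubstituted alkene, reduces neither the furan nor the silyl ethers and cannot migrate the double bond toward the furan, so C1 and C4 keep their configuration.

Step 17
Reactants: 24 2-[(2R,5S,6S,10R)-2,6,10-trimethyl-1-(TBS-oxy)-11-(TBDPS-oxy)undecan-5-yl]-4-[(TBDPS-oxy)methyl]furan
Product: 25 (2R,5S,6S,10R)-2,6,10-trimethyl-11-(TBDPS-oxy)-5-{4-[(TBDPS-oxy)methyl]furan-2-yl}undecan-1-ol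
Conditions: CSA (10 mol %), MeOH/CH2Cl2, 0 °C
Reagents that add atoms: none
Why: Acid-catalysed methanolysis cleaves a primary TBS ether far faster than primary TBDPS ethers, so only the C9 hydroxyl should be freed.

Step 18
Reactants: 25 (2R,5S,6S,10R)-2,6,10-trimethyl-11-(TBDPS-oxy)-5-{4-[(TBDPS-oxy)methyl]furan-2-yl}undecan-1-ol
Product: 26 (2R,5S,6S,10R)-2,6,10-trimethyl-11-(TBDPS-oxy)-5-{4-[(TBDPS-oxy)methyl]furan-2-yl}undecanal
Conditions: Dess–Martin periodinane, NaHCO3, CH2Cl2, 0 °C → rt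
Reagents that add atoms: none
Why: Dess–Martin oxidation gives the alpha-branched aldehyde under buffered, non-enolising conditions, so C1 should not epimerise, and the aldehyde is used at once.

Step 19
Reactants: 26 (2R,5S,6S,10R)-2,6,10-trimethyl-11-(TBDPS-oxy)-5-{4-[(TBDPS-oxy)methyl]furan-2-yl}undecanal
Product: 27 2-[(3R,6S,7S,11R)-3,7,11-trimethyl-12-(TBDPS-oxy)dodec-1-yn-6-yl]-4-[(TBDPS-oxy)methyl]furan
Conditions: dimethyl (1-diazo-2-oxopropyl)phosphonate, K2CO3, MeOH, 0 °C → rt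
Reagents that add atoms: dimethyl (1-diazo-2-oxopropyl)phosphonate, CC(=O)C(=[N+]=[N-])P(=O)(OC)OC
Why: Ohira–Bestmann homologation, in which the diazomethylphosphonate anion released by methanolysis adds to the aldehyde and loss of phosphate and nitrogen with 1,2-hydrogen shift gives the terminal alkyne with C8 as the new carbon under carbonate conditions mild enough to keep C1 intact.

Step 20
Reactants: 27 2-[(3R,6S,7S,11R)-3,7,11-trimethyl-12-(TBDPS-oxy)dodec-1-yn-6-yl]-4-[(TBDPS-oxy)methyl]furan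
Product: 29 (5S,8R)-8-methyl-5-[(2S,6R)-6-methyl-7-(TBDPS-oxy)heptan-2-yl]-3-[(TBDPS-oxy)methyl]-5,6,7,8-tetrahydronaphthalen-1-ol, via arene oxide 28 (not isolated)
Conditions: (Ph3P)AuNTf2 (5 mol %), CH2Cl2, rt
Reagents that add atoms: none
Why: Monovalent gold activates the terminal alkyne and the tethered furan alpha-carbon (future C10) attacks the internal alkyne carbon C9, giving a cyclopropyl gold carbene that opens to a carbonyl-conjugated dienyl carbene; the carbonyl oxygen then closes onto the carbene carbon to an oxepine, which is in equilibrium with arene oxide 28 (new C7–C8 bond) and opens to the phenol with oxygen on the former alkyne terminus C8. The closest known reaction type is the gold-catalysed intramolecular furan–alkyne phenol synthesis, here run through a less common all-carbon four-atom tether. Ring B (C1–C4, C9, C10) closes 6-exo-dig on the alkyne, and the arene closes by oxygen-to-carbene attack followed by 6π electrocyclisation of the oxepine. No stereocentre is created, and C1 and C4, set earlier, are not epimerisable under the neutral conditions. The step needs exo attack by the furan alpha-carbon in preference to hydration or intermolecular reaction of the alkyne, which the branching at both tether ends and the electron-rich silyloxymethyl furan should favour. It also needs the arene oxide to open toward C8, as is usual for this phenol synthesis, and a minor C7 phenol would still converge on the same ortho-quinone in step 21.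

Step 21
Reactants: 29 (5S,8R)-8-methyl-5-[(2S,6R)-6-methyl-7-(TBDPS-oxy)heptan-2-yl]-3-[(TBDPS-oxy)methyl]-5,6,7,8-tetrahydronaphthalen-1-ol
Product: 31 (5S,8R)-8-methyl-5-[(2S,6R)-6-methyl-7-(TBDPS-oxy)heptan-2-yl]-3-[(TBDPS-oxy)methyl]-5,6,7,8-tetrahydronaphthalene-1,2-diol, via ortho-quinone 30 (not isolated)
Conditions: IBX, DMF, rt; then aq. Na2S2O4
Reagents that add atoms: 2-iodoxybenzoic acid (IBX), O=C1OI(=O)(O)c2ccccc12
Why: IBX ortho-oxidation of phenols, in which the phenol binds to pentavalent iodine through oxygen and an oxygen atom is delivered intramolecularly to the only free ortho carbon, C7, giving ortho-quinone 30, which dithionite reduces in the same pot to the catechol.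

Step 22
Reactants: 31 (5S,8R)-8-methyl-5-[(2S,6R)-6-methyl-7-(TBDPS-oxy)heptan-2-yl]-3-[(TBDPS-oxy)methyl]-5,6,7,8-tetrahydronaphthalene-1,2-diol
Product: 32 (5S,8R)-1,2-bis(methoxymethoxy)-8-methyl-5-[(2S,6R)-6-methyl-7-(TBDPS-oxy)heptan-2-yl]-3-[(TBDPS-oxy)methyl]-5,6,7,8-tetrahydronaphthalene
Conditions: MOMCl, i-Pr2NEt, Bu4NI (cat.), CH2Cl2, 0 → 40 °C
Reagents that add atoms: chloromethyl methyl ether, COCCl
Why: O-Alkylation of both phenols with MOMCl protects the air-sensitive catechol as acetal ethers that tolerate fluoride, MnO2, carbodiimide and chlorite and are removed by acid at the end.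

Step 23
Reactants: 32 (5S,8R)-1,2-bis(methoxymethoxy)-8-methyl-5-[(2S,6R)-6-methyl-7-(TBDPS-oxy)heptan-2-yl]-3-[(TBDPS-oxy)methyl]-5,6,7,8-tetrahydronaphthalene
Product: 33 (2R,6S)-6-[(1S,4R)-7-(hydroxymethyl)-5,6-bis(methoxymethoxy)-4-methyl-1,2,3,4-tetrahydronaphthalen-1-yl]-2-methylheptan-1-ol
Conditions: Bu4NF, THF, rt
Reagents that add atoms: none
Why: Fluoride-mediated desilylation removes both TBDPS groups at once and leaves the MOM ethers untouched.

Step 24
Reactants: 33 (2R,6S)-6-[(1S,4R)-7-(hydroxymethyl)-5,6-bis(methoxymethoxy)-4-methyl-1,2,3,4-tetrahydronaphthalen-1-yl]-2-methylheptan-1-ol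
Product: 34 (5R,8S)-8-[(2S,6R)-7-hydroxy-6-methylheptan-2-yl]-3,4-bis(methoxymethoxy)-5-methyl-5,6,7,8-tetrahydronaphthalene-2-carbaldehyde
Conditions: MnO2 (activated, excess), CH2Cl2, rt
Reagents that add atoms: none
Why: Activated MnO2 oxidises benzylic alcohols selectively, so the C19 alcohol should become the aldehyde while the saturated C16 primary alcohol is unchanged.

Step 25
Reactants: 35 ferulic acid, (E)-3-(4-hydroxy-3-methoxyphenyl)prop-2-enoic acid
Product: 37 (E)-3-[3-methoxy-4-(methoxymethoxy)phenyl]prop-2-enoic acid, via methoxymethyl ester 36 (not isolated)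
Conditions: MOMCl (2.5 equiv), i-Pr2NEt, CH2Cl2, 0 °C → rt; then LiOH, THF/H2O, rt; HCl to pH 3
Reagents that add atoms: chloromethyl methyl ether, COCCl
Why: MOMCl alkylates phenol and carboxylate alike, and saponification of the labile methoxymethyl ester 36 then frees the acid while the base-stable aryl MOM ether remains.

Step 26
Reactants: 34 (5R,8S)-8-[(2S,6R)-7-hydroxy-6-methylheptan-2-yl]-3,4-bis(methoxymethoxy)-5-methyl-5,6,7,8-tetrahydronaphthalene-2-carbaldehyde; 37 (E)-3-[3-methoxy-4-(methoxymethoxy)phenyl]prop-2-enoic acid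
Product: 38 (2R,6S)-6-[(1S,4R)-7-formyl-5,6-bis(methoxymethoxy)-4-methyl-1,2,3,4-tetrahydronaphthalen-1-yl]-2-methylheptyl (E)-3-[3-methoxy-4-(methoxymethoxy)phenyl]prop-2-enoate
Conditions: EDC·HCl, DMAP, CH2Cl2, rt
Reagents that add atoms: none
Why: Steglich esterification of the only hydroxyl group (C16) with the protected ferulic acid, to which the aromatic aldehyde and the MOM ethers are inert.

Step 27
Reactants: 38 (2R,6S)-6-[(1S,4R)-7-formyl-5,6-bis(methoxymethoxy)-4-methyl-1,2,3,4-tetrahydronaphthalen-1-yl]-2-methylheptyl (E)-3-[3-methoxy-4-(methoxymethoxy)phenyl]prop-2-enoate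
Product: 39 (5R,8S)-8-[(2S,6R)-7-{[(E)-3-(3-methoxy-4-(methoxymethoxy)phenyl)prop-2-enoyl]oxy}-6-methylheptan-2-yl]-3,4-bis(methoxymethoxy)-5-methyl-5,6,7,8-tetrahydronaphthalene-2-carboxylic acid
Conditions: NaClO2, NaH2PO4, 2-methylbut-2-ene (large excess), t-BuOH/H2O, rt
Reagents that add atoms: sodium chlorite, [Na+].[O-]Cl=O
Why: Pinnick oxidation converts the aryl aldehyde into the C19 carboxylic acid, with the excess alkene scavenging hypochlorite so that the cinnamate double bond and the electron-rich arenes are not chlorinated.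

Step 28
Reactants: 39 (5R,8S)-8-[(2S,6R)-7-{[(E)-3-(3-methoxy-4-(methoxymethoxy)phenyl)prop-2-enoyl]oxy}-6-methylheptan-2-yl]-3,4-bis(methoxymethoxy)-5-methyl-5,6,7,8-tetrahydronaphthalene-2-carboxylic acid
Product: 40 (5R,8S)-3,4-dihydroxy-8-[(2S,6R)-7-{[(E)-3-(4-hydroxy-3-methoxyphenyl)prop-2-enoyl]oxy}-6-methylheptan-2-yl]-5-methyl-5,6,7,8-tetrahydronaphthalene-2-carboxylic acid (CNP0535851.1)
Conditions: 3 M aq. HCl, i-PrOH/THF, 45 °C, under argon
Reagents that add atoms: none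
Why: Acid-catalysed hydrolysis of the three aryl MOM acetals proceeds through oxocarbenium ions under conditions expected to be too mild to hydrolyse or transesterify the primary alkyl cinnamate, and exclusion of air protects the liberated catechol.

**Compound list**

1 | 4-bromofuran-2-carbaldehyde | O=Cc1cc(Br)co1 | starting material
2 | 4-(hydroxymethyl)furan-2-carbaldehyde | O=Cc1cc(CO)co1 | intermediate
3 | 4-[(TBDPS-oxy)methyl]furan-2-carbaldehyde | O=Cc1cc(CO[Si](c2ccccc2)(c2ccccc2)C(C)(C)C)co1 | intermediate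
4 | (E)-3-{4-[(TBDPS-oxy)methyl]furan-2-yl}prop-2-enal | O=C/C=C/c1cc(CO[Si](c2ccccc2)(c2ccccc2)C(C)(C)C)co1 | intermediate
5 | (R)-4-benzyl-3-propionyloxazolidin-2-one | CCC(=O)N1[C@H](Cc2ccccc2)COC1=O | starting material
6 | (Z)-dibutylboron enolate of 5 | C/C=C(\OB(CCCC)CCCC)N1[C@H](Cc2ccccc2)COC1=O | intermediate
7 | O-dibutylboryl aldolate of 8 | O=C1OC[C@@H](Cc2ccccc2)N1C(=O)[C@H](C)[C@@H](OB(CCCC)CCCC)/C=C/c1cc(CO[Si](c2ccccc2)(c2ccccc2)C(C)(C)C)co1 | intermediate
8 | (R)-4-benzyl-3-[(2R,3S,4E)-3-hydroxy-2-methyl-5-{4-[(TBDPS-oxy)methyl]furan-2-yl}pent-4-enoyl]oxazolidin-2-one | O=C1OC[C@@H](Cc2ccccc2)N1C(=O)[C@H](C)[C@@H](O)/C=C/c1cc(CO[Si](c2ccccc2)(c2ccccc2)C(C)(C)C)co1 | intermediate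
9 | (2S,3S,4E)-2-methyl-5-{4-[(TBDPS-oxy)methyl]furan-2-yl}pent-4-ene-1,3-diol | OC[C@H](C)[C@@H](O)/C=C/c1cc(CO[Si](c2ccccc2)(c2ccccc2)C(C)(C)C)co1 | intermediate
10 | (1E,3S,4S)-4-methyl-5-(TBS-oxy)-1-{4-[(TBDPS-oxy)methyl]furan-2-yl}pent-1-en-3-ol | CC(C)(C)[Si](C)(C)OC[C@H](C)[C@@H](O)/C=C/c1cc(CO[Si](c2ccccc2)(c2ccccc2)C(C)(C)C)co1 | intermediate
11 | (S)-3-bromo-2-methylpropan-1-ol | OC[C@H](C)CBr | starting material
12 | (S)-(3-bromo-2-methylpropoxy)(tert-butyl)diphenylsilane | CC(C)(C)[Si](c1ccccc1)(c1ccccc1)OC[C@H](C)CBr | intermediate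
13 | (R)-tert-butyl[(2-methyloct-7-en-1-yl)oxy]diphenylsilane | CC(C)(C)[Si](c1ccccc1)(c1ccccc1)OC[C@H](C)CCCCC=C | intermediate
14 | 3-[(5R)-5-methyl-6-(TBDPS-oxy)hexyl]-1,2,4-trioxolane (ozonide of 13) | CC(C)(C)[Si](c1ccccc1)(c1ccccc1)OC[C@H](C)CCCCC1OCOO1 | intermediate
15 | (R)-6-methyl-7-(TBDPS-oxy)heptanal | CC(C)(C)[Si](c1ccccc1)(c1ccccc1)OC[C@H](C)CCCCC=O | intermediate
16 | (R)-6-methyl-7-(TBDPS-oxy)heptanoic acid | CC(C)(C)[Si](c1ccccc1)(c1ccccc1)OC[C@H](C)CCCCC(=O)O | intermediate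
17 | (1E,3S,4S)-4-methyl-5-(TBS-oxy)-1-{4-[(TBDPS-oxy)methyl]furan-2-yl}pent-1-en-3-yl (R)-6-methyl-7-(TBDPS-oxy)heptanoate | CC(C)(C)[Si](c1ccccc1)(c1ccccc1)OC[C@H](C)CCCCC(=O)O[C@@H](/C=C/c1cc(CO[Si](c2ccccc2)(c2ccccc2)C(C)(C)C)co1)[C@@H](C)CO[Si](C)(C)C(C)(C)C | intermediate
18 | (E)-trimethylsilyl ketene acetal of ester 17 (C12 trans to OTMS) | CC(C)(C)[Si](c1ccccc1)(c1ccccc1)OC[C@H](C)CCC/C=C(/O[Si](C)(C)C)O[C@@H](/C=C/c1cc(CO[Si](c2ccccc2)(c2ccccc2)C(C)(C)C)co1)[C@@H](C)CO[Si](C)(C)C(C)(C)C | intermediate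
19 | trimethylsilyl ester of acid 20 | CC(C)(C)[Si](c1ccccc1)(c1ccccc1)OC[C@H](C)CCC[C@H](C(=O)O[Si](C)(C)C)[C@@H](c1cc(CO[Si](c2ccccc2)(c2ccccc2)C(C)(C)C)co1)/C=C/[C@@H](C)CO[Si](C)(C)C(C)(C)C | intermediate
20 | (2S,3S,4E,6R)-6-methyl-2-[(4R)-4-methyl-5-(TBDPS-oxy)pentyl]-7-(TBS-oxy)-3-{4-[(TBDPS-oxy)methyl]furan-2-yl}hept-4-enoic acid | CC(C)(C)[Si](c1ccccc1)(c1ccccc1)OC[C@H](C)CCC[C@H](C(=O)O)[C@@H](c1cc(CO[Si](c2ccccc2)(c2ccccc2)C(C)(C)C)co1)/C=C/[C@@H](C)CO[Si](C)(C)C(C)(C)C | intermediate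
21 | (2S,3S,4E,6R)-6-methyl-2-[(4R)-4-methyl-5-(TBDPS-oxy)pentyl]-7-(TBS-oxy)-3-{4-[(TBDPS-oxy)methyl]furan-2-yl}hept-4-en-1-ol | CC(C)(C)[Si](c1ccccc1)(c1ccccc1)OC[C@H](C)CCC[C@H](CO)[C@@H](c1cc(CO[Si](c2ccccc2)(c2ccccc2)C(C)(C)C)co1)/C=C/[C@@H](C)CO[Si](C)(C)C(C)(C)C | intermediate
22 | (2S,3S,4E,6R)-6-methyl-2-[(4R)-4-methyl-5-(TBDPS-oxy)pentyl]-7-(TBS-oxy)-3-{4-[(TBDPS-oxy)methyl]furan-2-yl}hept-4-en-1-yl 4-methylbenzenesulfonate | CC(C)(C)[Si](c1ccccc1)(c1ccccc1)OC[C@H](C)CCC[C@H](COS(=O)(=O)c1ccc(C)cc1)[C@@H](c1cc(CO[Si](c2ccccc2)(c2ccccc2)C(C)(C)C)co1)/C=C/[C@@H](C)CO[Si](C)(C)C(C)(C)C | intermediate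
23 | 2-[(2R,3E,5R,6S,10R)-2,6,10-trimethyl-1-(TBS-oxy)-11-(TBDPS-oxy)undec-3-en-5-yl]-4-[(TBDPS-oxy)methyl]furan | CC(C)(C)[Si](c1ccccc1)(c1ccccc1)OC[C@H](C)CCC[C@H](C)[C@@H](c1cc(CO[Si](c2ccccc2)(c2ccccc2)C(C)(C)C)co1)/C=C/[C@@H](C)CO[Si](C)(C)C(C)(C)C | intermediate
24 | 2-[(2R,5S,6S,10R)-2,6,10-trimethyl-1-(TBS-oxy)-11-(TBDPS-oxy)undecan-5-yl]-4-[(TBDPS-oxy)methyl]furan | CC(C)(C)[Si](c1ccccc1)(c1ccccc1)OC[C@H](C)CCC[C@H](C)[C@@H](c1cc(CO[Si](c2ccccc2)(c2ccccc2)C(C)(C)C)co1)CC[C@@H](C)CO[Si](C)(C)C(C)(C)C | intermediate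
25 | (2R,5S,6S,10R)-2,6,10-trimethyl-11-(TBDPS-oxy)-5-{4-[(TBDPS-oxy)methyl]furan-2-yl}undecan-1-ol | CC(C)(C)[Si](c1ccccc1)(c1ccccc1)OC[C@H](C)CCC[C@H](C)[C@@H](c1cc(CO[Si](c2ccccc2)(c2ccccc2)C(C)(C)C)co1)CC[C@@H](C)CO | intermediate
26 | (2R,5S,6S,10R)-2,6,10-trimethyl-11-(TBDPS-oxy)-5-{4-[(TBDPS-oxy)methyl]furan-2-yl}undecanal | CC(C)(C)[Si](c1ccccc1)(c1ccccc1)OC[C@H](C)CCC[C@H](C)[C@@H](c1cc(CO[Si](c2ccccc2)(c2ccccc2)C(C)(C)C)co1)CC[C@@H](C)C=O | intermediate
27 | 2-[(3R,6S,7S,11R)-3,7,11-trimethyl-12-(TBDPS-oxy)dodec-1-yn-6-yl]-4-[(TBDPS-oxy)methyl]furan (key-step precursor) | CC(C)(C)[Si](c1ccccc1)(c1ccccc1)OC[C@H](C)CCC[C@H](C)[C@@H](c1cc(CO[Si](c2ccccc2)(c2ccccc2)C(C)(C)C)co1)CC[C@@H](C)C#C | intermediate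
28 | C7–C8 arene oxide valence isomer of phenol 29 | CC(C)(C)[Si](c1ccccc1)(c1ccccc1)OC[C@H](C)CCC[C@H](C)[C@@H]1CC[C@@H](C)C2=C1C=C(CO[Si](c3ccccc3)(c3ccccc3)C(C)(C)C)C1OC21 | intermediate
29 | (5S,8R)-8-methyl-5-[(2S,6R)-6-methyl-7-(TBDPS-oxy)heptan-2-yl]-3-[(TBDPS-oxy)methyl]-5,6,7,8-tetrahydronaphthalen-1-ol (key-step product) | CC(C)(C)[Si](c1ccccc1)(c1ccccc1)OC[C@H](C)CCC[C@H](C)[C@@H]1CC[C@@H](C)c2c1cc(CO[Si](c3ccccc3)(c3ccccc3)C(C)(C)C)cc2O | intermediate
30 | (5S,8R)-8-methyl-5-[(2S,6R)-6-methyl-7-(TBDPS-oxy)heptan-2-yl]-3-[(TBDPS-oxy)methyl]-5,6,7,8-tetrahydronaphthalene-1,2-dione | CC(C)(C)[Si](c1ccccc1)(c1ccccc1)OC[C@H](C)CCC[C@H](C)[C@@H]1CC[C@@H](C)C2=C1C=C(CO[Si](c3ccccc3)(c3ccccc3)C(C)(C)C)C(=O)C2=O | intermediate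
31 | (5S,8R)-8-methyl-5-[(2S,6R)-6-methyl-7-(TBDPS-oxy)heptan-2-yl]-3-[(TBDPS-oxy)methyl]-5,6,7,8-tetrahydronaphthalene-1,2-diol | CC(C)(C)[Si](c1ccccc1)(c1ccccc1)OC[C@H](C)CCC[C@H](C)[C@@H]1CC[C@@H](C)c2c1cc(CO[Si](c3ccccc3)(c3ccccc3)C(C)(C)C)c(O)c2O | intermediate
32 | (5S,8R)-1,2-bis(methoxymethoxy)-8-methyl-5-[(2S,6R)-6-methyl-7-(TBDPS-oxy)heptan-2-yl]-3-[(TBDPS-oxy)methyl]-5,6,7,8-tetrahydronaphthalene | CC(C)(C)[Si](c1ccccc1)(c1ccccc1)OC[C@H](C)CCC[C@H](C)[C@@H]1CC[C@@H](C)c2c1cc(CO[Si](c3ccccc3)(c3ccccc3)C(C)(C)C)c(OCOC)c2OCOC | intermediate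
33 | (2R,6S)-6-[(1S,4R)-7-(hydroxymethyl)-5,6-bis(methoxymethoxy)-4-methyl-1,2,3,4-tetrahydronaphthalen-1-yl]-2-methylheptan-1-ol | OC[C@H](C)CCC[C@H](C)[C@@H]1CC[C@@H](C)c2c1cc(CO)c(OCOC)c2OCOC | intermediate
34 | (5R,8S)-8-[(2S,6R)-7-hydroxy-6-methylheptan-2-yl]-3,4-bis(methoxymethoxy)-5-methyl-5,6,7,8-tetrahydronaphthalene-2-carbaldehyde | OC[C@H](C)CCC[C@H](C)[C@@H]1CC[C@@H](C)c2c1cc(C=O)c(OCOC)c2OCOC | intermediate
35 | ferulic acid, (E)-3-(4-hydroxy-3-methoxyphenyl)prop-2-enoic acid | COc1cc(/C=C/C(=O)O)ccc1O | starting material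
36 | methoxymethyl (E)-3-[3-methoxy-4-(methoxymethoxy)phenyl]prop-2-enoate | COCOC(=O)/C=C/c1ccc(OCOC)c(OC)c1 | intermediate
37 | (E)-3-[3-methoxy-4-(methoxymethoxy)phenyl]prop-2-enoic acid | COCOc1ccc(/C=C/C(=O)O)cc1OC | intermediate
38 | (2R,6S)-6-[(1S,4R)-7-formyl-5,6-bis(methoxymethoxy)-4-methyl-1,2,3,4-tetrahydronaphthalen-1-yl]-2-methylheptyl (E)-3-[3-methoxy-4-(methoxymethoxy)phenyl]prop-2-enoate | COCOc1ccc(/C=C/C(=O)OC[C@H](C)CCC[C@H](C)[C@@H]2CC[C@@H](C)c3c2cc(C=O)c(OCOC)c3OCOC)cc1OC | intermediate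
39 | (5R,8S)-8-[(2S,6R)-7-{[(E)-3-(3-methoxy-4-(methoxymethoxy)phenyl)prop-2-enoyl]oxy}-6-methylheptan-2-yl]-3,4-bis(methoxymethoxy)-5-methyl-5,6,7,8-tetrahydronaphthalene-2-carboxylic acid | COCOc1ccc(/C=C/C(=O)OC[C@H](C)CCC[C@H](C)[C@@H]2CC[C@@H](C)c3c2cc(C(=O)O)c(OCOC)c3OCOC)cc1OC | intermediate
40 | (5R,8S)-3,4-dihydroxy-8-[(2S,6R)-7-{[(E)-3-(4-hydroxy-3-methoxyphenyl)prop-2-enoyl]oxy}-6-methylheptan-2-yl]-5-methyl-5,6,7,8-tetrahydronaphthalene-2-carboxylic acid (CNP0535851.1) | COc1cc(/C=C/C(=O)OC[C@H](C)CCC[C@H](C)[C@@H]2CC[C@@H](C)c3c2cc(C(=O)O)c(O)c3O)ccc1O | target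

**Step count and risks**

Total step count: 28.
Longest linear sequence: 23 steps (steps 1–6, 11–24 and 26–28, from 1 to 40).

Steps most likely to fail:

Step 20 (key step). Closure of ring B by the furan onto the gold-activated alkyne may be outpaced by hydration or oligomerisation of the terminal alkyne, because the four-carbon tether carries no gem-disubstituent, and the arene oxide may partly open toward C7. The fallback sets out from alkyne 27 and forms the same two bonds by a thermal intramolecular Diels–Alder reaction of the furan with the alkyne (o-dichlorobenzene, 200 °C, sealed vessel), which should give the 7-oxanorbornadiene cycloadduct F1. Treatment of this adduct with TsOH in CH2Cl2 should ionise the C10–O bridge bond and, after loss of the C7 proton, give the 7-hydroxy tetralin F2. IBX under the conditions of step 21 should oxidise F2 at its only free ortho carbon, C8, to the same ortho-quinone 30, and dithionite reduction brings the route back at catechol 31.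

Step 21. Oxygen transfer from iodine to the hindered ortho carbon may stall, or the ortho-quinone may tautomerise toward a quinone methide and be intercepted before it is reduced. The fallback sets out from phenol 29 and introduces the C7 oxygen in two known steps. Magnesium-mediated ortho-formylation (MgCl2, Et3N, paraformaldehyde, MeCN, reflux) should place a formyl group on C7, the only free ortho position, giving the salicylaldehyde F3. Dakin oxidation (H2O2, NaOH, THF/H2O, 0 °C) then replaces the formyl group by hydroxyl and rejoins the route at catechol 31.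

Step 16. Hydrogen transfer from diimide to a trans alkene that is branched at both allylic carbons may be too slow, so that disproportionation of diimide uses up the reagent before reduction is complete. The fallback sets out from alcohol 21 and moves the reduction to a hydroxyl-directed homogeneous hydrogenation with [Ir(cod)(PCy3)(py)]PF6 (H2 at 1 atm, CH2Cl2, rt), which should give the saturated primary alcohol F4 without touching furan or silyl ethers. Tosylation as in step 14 gives the saturated tosylate F5, and LiEt3BH as in step 15 displaces the tosylate and rejoins the route at 24.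

**Further compounds**

F1 | step 20 | 7-oxanorbornadiene cycloadduct of 27 (O bridging C7 and C10) | CC(C)(C)[Si](c1ccccc1)(c1ccccc1)OC[C@H](C)CCC[C@H](C)[C@@H]1CC[C@@H](C)C2=CC3OC12C=C3CO[Si](c4ccccc4)(c4ccccc4)C(C)(C)C
F2 | step 20 | (5R,8S)-5-methyl-8-[(2S,6R)-6-methyl-7-(TBDPS-oxy)heptan-2-yl]-3-[(TBDPS-oxy)methyl]-5,6,7,8-tetrahydronaphthalen-2-ol (7-hydroxy tetralin) | CC(C)(C)[Si](c1ccccc1)(c1ccccc1)OC[C@H](C)CCC[C@H](C)[C@@H]1CC[C@@H](C)c2c1cc(CO[Si](c3ccccc3)(c3ccccc3)C(C)(C)C)c(O)c2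
F3 | step 21 | C7-formyl derivative of phenol 29 (salicylaldehyde) | CC(C)(C)[Si](c1ccccc1)(c1ccccc1)OC[C@H](C)CCC[C@H](C)[C@@H]1CC[C@@H](C)c2c1cc(CO[Si](c3ccccc3)(c3ccccc3)C(C)(C)C)c(C=O)c2O
F4 | step 16 | saturated primary alcohol, 4,5-dihydro derivative of 21 | CC(C)(C)[Si](c1ccccc1)(c1ccccc1)OC[C@H](C)CCC[C@H](CO)[C@@H](c1cc(CO[Si](c2ccccc2)(c2ccccc2)C(C)(C)C)co1)CC[C@@H](C)CO[Si](C)(C)C(C)(C)C
F5 | step 16 | saturated tosylate, 4,5-dihydro derivative of 22 | CC(C)(C)[Si](c1ccccc1)(c1ccccc1)OC[C@H](C)CCC[C@H](COS(=O)(=O)c1ccc(C)cc1)[C@@H](c1cc(CO[Si](c2ccccc2)(c2ccccc2)C(C)(C)C)co1)CC[C@@H](C)CO[Si](C)(C)C(C)(C)C
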